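Slow as this coupling is, its two products together grow at a pace I can read as one number, the product clock: target plus isomer of the product at 10 h, divided by 10 h times the log-mean of the starting material remaining over the run 0.0546 h⁻¹. That is the spring reading, and the same division gives 0.0531 h⁻¹ in the summer run and 0.0542 h⁻¹ in the noon run, so I treat it as a pseudo-first-order constant in starting material.

| setting | spring | summer | noon | flask |
|---|---|---|---|---|
| starting material | 22 mM | 88 mM | 44 mM | 44 mM |
| coupling partner | 30.8 mM | 30.8 mM | 30.8 mM | 30.8 mM |
| protic impurity | 22 mM | 22 mM | 33 mM | 22.0 mM |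
| remark | run made earlier | run made earlier | run made earlier |  |
| time |  |  |  | 10 h |

| run | time / h | target / % | isomer of the product / % | starting material / % |
|---|---|---|---|---|
| spring | 0.667 | 1.7 | 3.1 | 92.3 |
| spring | 2.00 | 3.1 | 6.0 | 78.9 |
| spring | 4.00 | 6.6 | 10.7 | 61.6 |
| spring | 5.00 | 8.3 | 13.5 | 55.5 |
| spring | 8.00 | 10.2 | 18.3 | 41.0 |
| spring | 10.0 | 11.9 | 20.8 | 32.3 |
| summer | 0.833 | 1.5 | 3.0 | 89.9 |
| summer | 1.33 | 2.3 | 5.2 | 85.8 |
| summer | 2.00 | 3.6 | 5.7 | 80.0 |
| summer | 4.00 | 6.5 | 12.3 | 67.0 |
| summer | 6.00 | 7.8 | 18.1 | 56.6 |
| summer | 10.0 | 9.4 | 26.4 | 42.8 |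
| noon | 2.00 | 4.2 | 6.4 | 75.1 |
| noon | 4.00 | 4.9 | 10.6 | 57.0 |
| noon | 6.00 | 8.6 | 15.3 | 44.5 |
| noon | 8.00 | 9.2 | 17.4 | 36.0 |
| noon | 10.0 | 10.8 | 20.8 | 30.2 |

(scatter of a reading: 0.5 percentage points)

* the target in the flask at 10 h, as a percentage of the starting material charged
* the isomer of the product in the flask at 10 h, as a percentage of the starting material charged
* the starting material in the flask at 10 h, as a percentage of the starting material charged
* concentration of coupling partner at 10 h, in mM

The flask has the protic impurity charge of spring and summer and a starting material charge between theirs, so I take its starting material at 10 h midway between their readings, 37.5%. The clock then gives 34.8% of products, and, counting one coupling partner per product, 15.5 mM of coupling partner left.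

The forecast, a little apart from my reckoning, says 11% target, 23.5% isomer of the product, 36.5% starting material and 15.6 mM coupling partner, and it reads the shortfall in the earlier runs as “a third, unseen sink”.

The flask gives 11.4% target, 22.8% isomer of the product, 36.8% starting material and 15.8 mM coupling partner, each inside the forecast's range.

    starting material ⇌ tight pair (K = 0.0700, k = 1.55 × 10⁻⁵ s⁻¹)
    tight pair ⇌ loose pair (K = 1.87, k = 0.225 s⁻¹)
    coupling partner + tight pair → target (k = 4.65 M⁻¹ s⁻¹)
    coupling partner + loose pair → isomer of the product (k = 107 M⁻¹ s⁻¹)
    starting material + protic impurity → quenched substrate (k = 8.95 × 10⁻⁴ M⁻¹ s⁻¹)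
    tight pair → decomposed reagent (k = 1.49 × 10⁻⁴ s⁻¹)

At 10.0 h the flask still holds 51.2% of its coupling partner, while tight pair stands at 0%, made and used at a ratio of 1.00. The clock, given the flask's own starting material, leaves 15.6 mM of coupling partner.

For the neighbour charged with 110 mM of starting material, taking summer's remaining starting material, the clock asks 40.5 mM of coupling partner, more than the 30.8 mM charged. That neighbour ends with 0 mM coupling partner, 6.72% target, 21.3% isomer of the product and 47.6% starting material: coupling partner is its limiting reagent.

(The runs come from a simulation from invented constants; noise was put on by code.)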